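**Strategy**

Everything rests on disconnecting the C2–C3 bond of the dihydrofuran ring (benzofuran numbering). C2 is a benzylic ether carbon carrying the trimethoxyphenyl group, and C3 has only a methyl group and the benzo ring as substituents. That is what results when a carbene centred on C3 inserts into a C–H bond of an ArCH2–O ether. One rhodium-catalysed step therefore closes the furan ring, makes C2–C3 and sets C3 by catalyst control; C2 is then equilibrated to trans. The precursor is a 1-diazoethyl arene with an ortho trimethoxybenzyl ether, made from 2,3,4-trihydroxyacetophenone. Its O6 allyl ether later migrates to C5, and oxidative methoxylation at C5 completes the dienone.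

Key step: step 6

Remark on numbering: locants follow the benzofuran skeleton of the target (O1, C2 aryl, C3 methyl, C3a, C4, C5 allyl/OMe, C6 carbonyl, C7 OMe, C7a).

Remark on design: O6 is masked as its allyl ether from the first step, so the protecting group of the key step is also the allyl source for C5 and no hydrogenolysis is needed near the benzylic C2–O1 bond.

Assumption: Rh2(S-PTAD)4 is taken to deliver the 3S configuration; if the sense of induction is the opposite, Rh2(R-PTAD)4 is used and nothing else changes.

**Route**

Step 1
Reactants: 1 2,3,4-trihydroxyacetophenone; 2 allyl bromide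
Product: 3 1-[4-(allyloxy)-2,3-dihydroxyphenyl]ethan-1-one
Conditions: 2 (1.05 equiv), NaHCO3 (1.2 equiv), DMF, 40 °C
Reagents that add atoms: none
Why: Williamson etherification under weak-base control: only the 4-OH, acidified by the para acetyl group and not tied up in the hydrogen-bonded chelate with the carbonyl, is ionised by NaHCO3, so mono-O-allylation at O4 should dominate.

Step 2
Reactants: 3 1-[4-(allyloxy)-2,3-dihydroxyphenyl]ethan-1-one
Product: 4 1-[4-(allyloxy)-2-hydroxy-3-methoxyphenyl]ethan-1-one
Conditions: MeI (1.1 equiv), K2CO3 (1.1 equiv), acetone, rt to 40 °C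
Reagents that add atoms: iodomethane, CI
Why: Williamson methylation: the 2-OH is held in the six-membered hydrogen-bonded chelate with the acetyl oxygen and reacts much more slowly than the free 3-OH, so methylation should stop at O3.

Step 3
Reactants: 4 1-[4-(allyloxy)-2-hydroxy-3-methoxyphenyl]ethan-1-one; 5 3,4,5-trimethoxybenzyl bromide
Product: 6 1-{4-(allyloxy)-3-methoxy-2-[(3,4,5-trimethoxybenzyl)oxy]phenyl}ethan-1-one
Conditions: 5 (1.1 equiv), K2CO3 (1.5 equiv), DMF, 60 °C
Reagents that add atoms: none
Why: Williamson etherification: in warm DMF the chelated phenol is deprotonated and alkylated by the reactive benzylic bromide, which installs the O–CH2–aryl group whose C–H bond the carbene will attack.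

Step 4
Reactants: 6 1-{4-(allyloxy)-3-methoxy-2-[(3,4,5-trimethoxybenzyl)oxy]phenyl}ethan-1-one
Product: 7 (E)-{1-[4-(allyloxy)-3-methoxy-2-[(3,4,5-trimethoxybenzyl)oxy]phenyl]ethylidene}hydrazine
Conditions: N2H4·H2O (10 equiv), AcOH (cat.), EtOH, 80 °C, argon
Reagents that add atoms: hydrazine, NN
Why: Hydrazone formation by condensation of the aryl methyl ketone with hydrazine: the large excess suppresses azine formation, and exclusion of air prevents diimide reduction of the allyl group (the C=N geometry is immaterial for the next step).

Step 5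
Reactants: 7 (E)-{1-[4-(allyloxy)-3-methoxy-2-[(3,4,5-trimethoxybenzyl)oxy]phenyl]ethylidene}hydrazine
Product: 8 1-(allyloxy)-4-(1-diazoethyl)-2-methoxy-3-[(3,4,5-trimethoxybenzyl)oxy]benzene
Conditions: activated MnO2 (8 equiv), CH2Cl2, 0 °C, dark; cold filtration through Celite; solution used at once
Reagents that add atoms: none
Why: Dehydrogenation of an N-unsubstituted hydrazone to the diazoalkane with MnO2, the standard entry to diazo compounds without an acceptor group; the low temperature and immediate use limit azine formation and thermal loss of nitrogen.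

Step 6
Reactants: 8 1-(allyloxy)-4-(1-diazoethyl)-2-methoxy-3-[(3,4,5-trimethoxybenzyl)oxy]benzene
Product: 9 (2R,3S)-6-(allyloxy)-7-methoxy-3-methyl-2-(3,4,5-trimethoxyphenyl)-2,3-dihydro-1-benzofuran (cis)
Conditions: Rh2(S-PTAD)4 (1 mol %), CH2Cl2, −20 to 0 °C, solution of 8 added slowly
Reagents that add atoms: none
Why: Rh2(S-PTAD)4, the divalent rhodium dimer dirhodium tetrakis[(S)-N-phthaloyl-(1-adamantyl)glycinate], takes up diazoalkane 8, expels N2 and forms a rhodium carbene whose carbon carries the arene and the methyl group; this carbene inserts into one of the two enantiotopic C–H bonds of the O–CH2–aryl group through a concerted, asynchronous, hydride-transfer-like three-centre transition state. The closest known reaction type is the enantioselective intramolecular C–H insertion of hydrazone-derived carbenes bearing two donor substituents into benzylic ether C–H bonds under chiral dirhodium tetracarboxylate catalysis, which gives cis-2,3-disubstituted 2,3-dihydrobenzofurans. The furan ring closes by 1,5-insertion, that is through a five-membered cyclic transition state made of the carbene carbon (C3), C3a, C7a, O1 and the benzylic carbon (C2). C3 is set by the chiral carboxylate ligands, which leave one face of the carbene open; C2 is set in the same event, the compact transition state placing the aryl group and the methyl group on the same side, and is corrected in step 7. The step needs insertion to win over 1,2-hydride migration from the methyl group, azine formation and any reaction at the allyl ether: two donor substituents make the carbene weakly electrophilic, which slows hydride migration and cyclopropanation, slow addition keeps the diazoalkane dilute, the C–H bond is activated by both O1 and the electron-rich trimethoxyphenyl ring and held at 1,5 distance, and the allyl ether sits para to the carbene and cannot be reached.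

Step 7
Reactants: 9 (2R,3S)-6-(allyloxy)-7-methoxy-3-methyl-2-(3,4,5-trimethoxyphenyl)-2,3-dihydro-1-benzofuran (cis)
Product: 10 (2S,3S)-6-(allyloxy)-7-methoxy-3-methyl-2-(3,4,5-trimethoxyphenyl)-2,3-dihydro-1-benzofuran (trans)
Conditions: CF3CO2H (10 equiv), CH2Cl2, 0 °C to rt
Reagents that add atoms: none
Why: Acid-mediated epimerisation of a 2-aryl-2,3-dihydrobenzofuran by reversible SN1 opening of the C2–O1 bond to the 3,4,5-trimethoxybenzyl cation and re-closure by the phenol oxygen: this should funnel the cis isomer to the more stable trans isomer, inverting C2 only, while C3 is not part of the ionising bond and keeps its configuration.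

Step 8
Reactants: 10 (2S,3S)-6-(allyloxy)-7-methoxy-3-methyl-2-(3,4,5-trimethoxyphenyl)-2,3-dihydro-1-benzofuran (trans)
Product: 12 (2S,3S)-5-allyl-7-methoxy-3-methyl-2-(3,4,5-trimethoxyphenyl)-2,3-dihydro-1-benzofuran-6-ol, via ortho-dienone 11 (not isolated)
Conditions: N,N-diethylaniline, 190 °C, sealed tube, argon
Reagents that add atoms: none
Why: Aromatic Claisen rearrangement: the [3,3] shift can end in a phenol only at C5, the single ortho carbon that carries hydrogen (C7 bears OMe), so tautomerisation of dienone 11 should deliver the 5-allyl phenol without touching either stereocentre.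

Step 9
Reactants: 12 (2S,3S)-5-allyl-7-methoxy-3-methyl-2-(3,4,5-trimethoxyphenyl)-2,3-dihydro-1-benzofuran-6-ol
Product: 14 (2S,3S,5R)-5-allyl-5,7-dimethoxy-3-methyl-2-(3,4,5-trimethoxyphenyl)-3,5-dihydro-1-benzofuran-6(2H)-one, via aryloxy(acetoxy)phenyliodane 13 (not isolated)
Conditions: PhI(OAc)2 (1.1 equiv), MeOH, −20 to 0 °C; aq. NaHCO3 work-up; chromatographic separation of the C5 epimers
Reagents that add atoms: methanol, CO
Why: Oxidative dearomatisation of a phenol with the trivalent iodine reagent PhI(OAc)2 in methanol (ortho-quinol ether formation): ligand exchange gives iodane 13, loss of iodobenzene leaves a phenoxenium-type electrophile, and methanol adds at the allyl-bearing ortho carbon C5 to give the 6,6-disubstituted cyclohexa-2,4-dienone, stabilised as the vinylogous ester O1–C7a=C7–C6=O; C5 is formed without useful bias from the remote C2 and C3 centres, so both epimers are expected and the 5R isomer (methoxy group on the face of the C3 methyl group) is separated.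

**Compound list**

1 | 2,3,4-trihydroxyacetophenone | CC(=O)c1ccc(O)c(O)c1O | starting material
2 | allyl bromide | C=CCBr | starting material
3 | 1-[4-(allyloxy)-2,3-dihydroxyphenyl]ethan-1-one | CC(=O)c1ccc(OCC=C)c(O)c1O | intermediate
4 | 1-[4-(allyloxy)-2-hydroxy-3-methoxyphenyl]ethan-1-one | CC(=O)c1ccc(OCC=C)c(OC)c1O | intermediate
5 | 3,4,5-trimethoxybenzyl bromide | COc1cc(CBr)cc(OC)c1OC | starting material
6 | 1-{4-(allyloxy)-3-methoxy-2-[(3,4,5-trimethoxybenzyl)oxy]phenyl}ethan-1-one | CC(=O)c1ccc(OCC=C)c(OC)c1OCc1cc(OC)c(OC)c(OC)c1 | intermediate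
7 | (E)-{1-[4-(allyloxy)-3-methoxy-2-[(3,4,5-trimethoxybenzyl)oxy]phenyl]ethylidene}hydrazine | C/C(=N\N)c1ccc(OCC=C)c(OC)c1OCc1cc(OC)c(OC)c(OC)c1 | intermediate
8 | 1-(allyloxy)-4-(1-diazoethyl)-2-methoxy-3-[(3,4,5-trimethoxybenzyl)oxy]benzene | C=CCOc1ccc(C(C)=[N+]=[N-])c(OCc2cc(OC)c(OC)c(OC)c2)c1OC | intermediate (key-step precursor, used in solution)
9 | (2R,3S)-6-(allyloxy)-7-methoxy-3-methyl-2-(3,4,5-trimethoxyphenyl)-2,3-dihydro-1-benzofuran (cis) | COc1c(OCC=C)ccc2c1O[C@@H](c1cc(OC)c(OC)c(OC)c1)[C@H]2C | intermediate (key-step product)
10 | (2S,3S)-6-(allyloxy)-7-methoxy-3-methyl-2-(3,4,5-trimethoxyphenyl)-2,3-dihydro-1-benzofuran (trans) | COc1c(OCC=C)ccc2c1O[C@H](c1cc(OC)c(OC)c(OC)c1)[C@H]2C | intermediate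
11 | (2S,3S)-5-allyl-7-methoxy-3-methyl-2-(3,4,5-trimethoxyphenyl)-3,5-dihydro-1-benzofuran-6(2H)-one (C5 not defined) | C=CCC1C=C2C(=C(OC)C1=O)O[C@H](c1cc(OC)c(OC)c(OC)c1)[C@H]2C | intermediate (not isolated)
12 | (2S,3S)-5-allyl-7-methoxy-3-methyl-2-(3,4,5-trimethoxyphenyl)-2,3-dihydro-1-benzofuran-6-ol | COc1c(O)c(CC=C)cc2c1O[C@H](c1cc(OC)c(OC)c(OC)c1)[C@H]2C | intermediate
13 | {[(2S,3S)-5-allyl-7-methoxy-3-methyl-2-(3,4,5-trimethoxyphenyl)-2,3-dihydro-1-benzofuran-6-yl]oxy}(acetoxy)phenyl-λ3-iodane | CC(=O)OI(c1ccccc1)Oc1c(CC=C)cc2c(c1OC)O[C@H](c1cc(OC)c(OC)c(OC)c1)[C@H]2C | intermediate (not isolated)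
14 | (2S,3S,5R)-5-allyl-5,7-dimethoxy-3-methyl-2-(3,4,5-trimethoxyphenyl)-3,5-dihydro-1-benzofuran-6(2H)-one | C=CC[C@@]1(OC)C=C2C(=C(OC)C1=O)O[C@H](c1cc(OC)c(OC)c(OC)c1)[C@H]2C | target

**Step count and risk**

Total step count: 9. Longest linear sequence: 9 steps (from 1).

Steps most likely to fail:

Step 9. What may go wrong: capture of methanol at the wrong ring carbon of the oxidised phenol. Ketal formation at the methoxy-bearing C7 is the site normally preferred by 2-methoxyphenols, and attack at the ring-fusion carbon C3a is also possible. Facial attack at C5 is unselective, and the dienone may undergo acid-promoted allyl migration. Against ketal formation stand only the twisted, doubly flanked C7 methoxy group and the crowding of a gem-dimethoxy carbon between C6 and C7a. Mis-oxidised material and the 5S epimer should return to 12 on reduction with Zn in AcOH.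

The fallback makes the quaternary carbon by C–C bond formation at a carbonyl group whose position is unambiguous, instead of by C–O bond formation on a delocalised cation. It sets out from 10 and comes back at 14.
- The zerovalent palladium complex Pd(PPh3)4 with morpholine in THF removes the allyl group and gives (2S,3S)-7-methoxy-3-methyl-2-(3,4,5-trimethoxyphenyl)-2,3-dihydro-1-benzofuran-6-ol F1.
- Teuber oxidation with (KSO3)2NO in KH2PO4-buffered aqueous acetone at 0 °C places the second oxygen on C5, the only carbon ortho to the hydroxyl that still carries hydrogen. It gives (2S,3S)-7-methoxy-3-methyl-2-(3,4,5-trimethoxyphenyl)-2,3-dihydro-1-benzofuran-5,6-dione F2, which is used at once to forestall tautomerisation through the C3–H bond.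
- Allylindium sesquibromide (C3H5)3In2Br3, prepared beforehand from allyl bromide 2 and indium powder in DMF, adds at −40 °C to the C5 carbonyl in a Barbier-type 1,2-allylation. The C6 carbonyl is deactivated as part of the vinylogous ester O1–C7a=C7–C6=O. After separation of the C5 epimers this gives (2S,3S,5R)-5-allyl-5-hydroxy-7-methoxy-3-methyl-2-(3,4,5-trimethoxyphenyl)-3,5-dihydro-1-benzofuran-6(2H)-one F3.
- Purdie methylation of the tertiary hydroxyl (MeI, Ag2O, CH2Cl2, dark) then gives 14.

Step 6. What may go wrong: 1,2-hydride migration from the methyl group within the rhodium carbene (formation of the vinyl arene), azine formation from diazoalkane that has not yet reached the catalyst, or weak discrimination of the carbene faces by the catalyst.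

The fallback forms the same C2–C3 bond photochemically, by hydrogen transfer and biradical recombination, and obtains the enantiomer by resolution. It sets out from 6 and comes back at 10.
- Norrish–Yang-type photocyclisation of ketone 6 (350 nm, benzene, argon): the excited carbonyl oxygen abstracts a hydrogen from the O–CH2–aryl group and the resulting 1,5-biradical closes. This gives 6-(allyloxy)-7-methoxy-3-methyl-2-(3,4,5-trimethoxyphenyl)-2,3-dihydro-1-benzofuran-3-ol F4 as a racemic mixture of diastereomers.
- Ionic deoxygenation with Et3SiH and CF3CO2H in CH2Cl2 removes the tertiary benzylic hydroxyl. Under the same acid the product equilibrates to the trans ether, obtained as 10 together with its enantiomer (2R,3R)-6-(allyloxy)-7-methoxy-3-methyl-2-(3,4,5-trimethoxyphenyl)-2,3-dihydro-1-benzofuran F5.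
- Preparative chromatography on a chiral stationary phase delivers 10.

Step 7. What may go wrong: loss of the C3 proton from the ring-opened benzylic cation followed by re-protonation (erosion of enantiopurity), incomplete cis-to-trans conversion, or attack of the acid on the allyl ether.

The fallback secures stereochemical purity by a diastereomeric derivative instead of by the equilibration alone. It sets out from 12 (material carried through step 8 without stereochemical purification) and comes back at 12.
- Esterification with (1S)-camphanoyl chloride (Et3N, DMAP, CH2Cl2) gives (2S,3S)-5-allyl-7-methoxy-3-methyl-2-(3,4,5-trimethoxyphenyl)-2,3-dihydro-1-benzofuran-6-yl (1S,4R)-4,7,7-trimethyl-3-oxo-2-oxabicyclo[2.2.1]heptane-1-carboxylate F6.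
- Crystallisation or chromatography frees F6 from the diastereomeric esters derived from the enantiomeric and cis phenols.
- Saponification (LiOH, THF–H2O) returns 12.

**Further compounds**

F1 | step 9 | (2S,3S)-7-methoxy-3-methyl-2-(3,4,5-trimethoxyphenyl)-2,3-dihydro-1-benzofuran-6-ol | COc1c(O)ccc2c1O[C@H](c1cc(OC)c(OC)c(OC)c1)[C@H]2C
F2 | step 9 | (2S,3S)-7-methoxy-3-methyl-2-(3,4,5-trimethoxyphenyl)-2,3-dihydro-1-benzofuran-5,6-dione | O=C1C=C2C(=C(OC)C1=O)O[C@H](c1cc(OC)c(OC)c(OC)c1)[C@H]2C
F3 | step 9 | (2S,3S,5R)-5-allyl-5-hydroxy-7-methoxy-3-methyl-2-(3,4,5-trimethoxyphenyl)-3,5-dihydro-1-benzofuran-6(2H)-one | C=CC[C@@]1(O)C=C2C(=C(OC)C1=O)O[C@H](c1cc(OC)c(OC)c(OC)c1)[C@H]2C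
F4 | step 6 | 6-(allyloxy)-7-methoxy-3-methyl-2-(3,4,5-trimethoxyphenyl)-2,3-dihydro-1-benzofuran-3-ol (racemic mixture of diastereomers) | COc1c(OCC=C)ccc2c1OC(c1cc(OC)c(OC)c(OC)c1)C2(C)O
F5 | step 6 | (2R,3R)-6-(allyloxy)-7-methoxy-3-methyl-2-(3,4,5-trimethoxyphenyl)-2,3-dihydro-1-benzofuran | COc1c(OCC=C)ccc2c1O[C@@H](c1cc(OC)c(OC)c(OC)c1)[C@@H]2C
F6 | step 7 | (2S,3S)-5-allyl-7-methoxy-3-methyl-2-(3,4,5-trimethoxyphenyl)-2,3-dihydro-1-benzofuran-6-yl (1S,4R)-4,7,7-trimethyl-3-oxo-2-oxabicyclo[2.2.1]heptane-1-carboxylate | COc1c(OC(=O)[C@@]34CC[C@@](C)(C(=O)O3)C4(C)C)c(CC=C)cc2c1O[C@H](c1cc(OC)c(OC)c(OC)c1)[C@H]2C
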